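Reagent has a half-life of 0.66 d by its loss to side product alone, while the solid substrate must dissolve before it can meet reagent.

    dissolved substrate + reagent → target (k1 = 0.087 L mol⁻¹ h⁻¹)
    solid substrate + protic impurity → quenched substrate (k2 = 4.5 L mol⁻¹ h⁻¹)
    solid substrate ⇌ dissolved substrate, rate k3*(cs3 - [dissolved substrate]) while solid is left; crystals form when [dissolved substrate] > cs3 (cs3 = 0.15 M, k3 = 0.056 h⁻¹)
    solid product ⇌ target, rate k4*(cs4 - [target]) while solid is left; crystals form when [target] > cs4 (cs4 = 0.13 M, k4 = 2.0 h⁻¹)
    reagent → side product (k5 = 0.044 h⁻¹)

solid substrate 0.36 M; reagent 0.720 M; protic impurity 0.0720 M; time 15 d

- for target the solid product is counted in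
- as a solid, counted per litre of solution: solid substrate, solid product
- at the start none of the solid substrate is in solution
- what has only dissolved of solid substrate counts as not reacted
- the reaction counts as stopped when no species that holds the solid substrate changes by six tenths of a point or more over the second half of the time
- run time (flask): 15 d

1. at 15 d, what has stopped the reaction, if anything has (for what has run out or reacted, a solid counts together with what of it has only dissolved) (the reagent has run out first / it is still moving / all of the solid substrate has reacted)
2. the target standing at 15 d, as a percentage of the solid substrate charged

Write D for dissolved substrate, c* for its solubility (0.15 M), k_D for the dissolution coefficient (0.056 h⁻¹), k_T for the rate constant of target formation (0.087 L mol⁻¹ h⁻¹) and k_L for that of reagent loss (0.044 h⁻¹). At any moment the share of consumed reagent that reaches target, the selectivity, is k_T·D/(k_L + k_T·D). Two chemists dispute which D belongs there.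

The saturation side puts D at c*, which gives a share of 22.9 % and target at 45.7 % of the charge. The lag side answers that D starts at zero and that the reagent lifetime 1/k_L = 22.7 h is longer than the filling time 1/k_D = 17.9 h by a factor of 1.27, too little for D to stand at c* while the reagent lasts.

My own reckoning takes the lag side. Averaging the filling curve over the decaying reagent gives D_w = c*·k_D/(k_D + k_L) = 0.0840 M. Putting D_w into the selectivity gives the reagent-weighted share φ 14.2 %, so φ times the reagent charge is 0.103 M, or 28.5 % of the charge. I expect this to run high, because target formation drains D at k_T times the reagent charge, 0.0626 h⁻¹, faster than k_D at the start. The saturation side's region is where k_D/(k_D + k_L) nears one; here it is 0.560.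

The forecast, from the lag side, differs from my number: the reagent has run out first, with 23 %, the share being one that “rises from about 3% to about 20%”.

The simulation gives the reagent has run out first, with 0 % of the reagent left and 22.7 % as target. By 1.50 d the reagent loss in this flask had 85 % of its turnover behind it, while dissolved substrate stood at 0.106 M, less than c*. The target of this flask, 0.0817 M, is a factor f = 0.796 of φ times the reagent charge.

φ is reckoned from c*, k_D, k_T and k_L, and these are the same in the neighbour flask with 0.90 M of solid substrate, so its φ is the same too. φ times the reagent charge is then 11.4 % of that flask's charge, and f, taken over from the first flask, brings that to 9.08 %. Its computed yield is 9.08 %, with 0 % of the reagent left and 66.3 % still solid.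

The numbers of this flask come from no measurement; the rest is arithmetic.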